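**Retrosynthetic overview**

1. Feature: C3 of the pyrrole ring is a bromine-bearing carbon next to C2, so N1–C2–C3 can come from a tribromoacetamide that already carries the C3 bromine, and C4–C5 from an N-vinyl group.
2. Key disconnection: the C3–C4 bond, formed by copper-mediated 5-endo radical closure of the tribromoacetyl enamide 6 with radical-polar crossover to the unsaturated lactam 7. This closes the only ring.
3. After ring closure, one C3 bromine of 7 is moved to C4 (9) and nitrogen is freed at the stable lactam stage (10). POBr3 then converts C2=O into C2–Br with aromatisation (11), and NBS fills C5 (12).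
4. Nitrogen carries a diphenylmethyl group: it is bulky, its phenyl rings do not take up positive bromine as alkoxy-substituted benzyl groups would, and hot acid removes it.
5. Enamide 6 is assembled from benzhydrylamine, acetaldehyde and tribromoacetyl chloride by imine acylation.

Key step: step 3

Remark on the chemistry: atom numbers N1 and C2–C5 are those of the pyrrole ring of the target and are kept for all ring intermediates. Compounds 11 and 12 are assumed to be light- and acid-sensitive, so they are handled cold and in the dark, and 11 is carried on crude.

**Route**

Step 1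
Reactants: 1 tribromoacetic acid
Product: 2 tribromoacetyl chloride
Conditions: (COCl)2, DMF (cat.), CH2Cl2, 0 °C to rt; concentrate, use crude
Reagents that add atoms: oxalyl chloride, ClC(=O)C(=O)Cl
Why: Acid chloride formation with oxalyl chloride under DMF catalysis (chloroiminium activation) runs cold, which avoids the decarboxylation to bromoform that tribromoacetic acid suffers on heating.

Step 2
Reactants: 3 diphenylmethanamine (benzhydrylamine); 4 acetaldehyde; 2 tribromoacetyl chloride
Product: 6 2,2,2-tribromo-N-(diphenylmethyl)-N-vinylacetamide, via (E)-N-(diphenylmethyl)ethan-1-imine 5 (not isolated)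
Conditions: 3, MeCHO, MgSO4, CH2Cl2, 0 °C; filter; 2, then Et3N, –20 °C to rt
Reagents that add atoms: none
Why: Amine–aldehyde condensation gives the imine, whose nitrogen is acylated by 2 to an N-acyliminium ion that Et3N deprotonates at the methyl group (enamide synthesis by acylation of an enolisable imine); the acetaldimine is used at once because it self-condenses, and the base is added last so that it meets the acyliminium salt and not free 2.

Step 3
Reactants: 6 2,2,2-tribromo-N-(diphenylmethyl)-N-vinylacetamide
Product: 7 3,3-dibromo-1-(diphenylmethyl)-1,3-dihydro-2H-pyrrol-2-one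
Conditions: CuBr (0.3 equiv), tris(2-pyridylmethyl)amine (0.3 equiv), Na2CO3 (1.5 equiv), degassed toluene, 50 °C
Reagents that add atoms: none
Why: The CuBr–tris(2-pyridylmethyl)amine complex (monovalent copper) abstracts a bromine atom from the CBr3 group, and the electrophilic dibromoacetamide radical adds to the terminal vinyl carbon, forming C3–C4 and leaving a radical at C5 next to nitrogen. The divalent copper bromide complex made in the abstraction oxidises this radical (directly or through the C5 bromide) to an N-acyliminium ion, which gives up the C4 proton to Na2CO3 to form the C4=C5 enamide and returns monovalent copper. The closest known reaction type is the copper–amine mediated radical-polar crossover cyclisation of trichloroacetyl enamides to unsaturated gamma-lactams. The pyrrole ring is closed in the 5-endo-trig mode and no stereocentre is formed. The step needs 5-endo closure to beat 4-exo closure and simple reduction: the 4-exo path would give a strained beta-lactam carrying a primary radical and reopens, whereas the C5 radical is drained irreversibly by electron transfer to copper. The bulky diphenylmethyl group should sit on the carbonyl-oxygen side of the amide and so hold the vinyl group next to the radical carbon.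

Step 4
Reactants: 7 3,3-dibromo-1-(diphenylmethyl)-1,3-dihydro-2H-pyrrol-2-one
Product: 9 3,4-dibromo-1-(diphenylmethyl)-1,5-dihydro-2H-pyrrol-2-one, via 3-bromo-1-(diphenylmethyl)-1H-pyrrol-2-ol 8 (not isolated)
Conditions: HBr (33% in AcOH, 0.1 equiv), CH2Cl2, 0 °C to rt, dark
Reagents that add atoms: none
Why: Proposed new method: bromide should attack one bromine on C3 because the leaving group is the aromatic 2-hydroxypyrrole 8, and the Br2 set free then returns to the ring, where attack at C3 or C5 only regenerates positive-bromine donors while attack at C4 followed by proton loss and ketonisation at C5 gives the conjugated lactam 9, whose two vinylic C–Br bonds cannot give bromine back, so the mixture should drain to 9 with HBr regenerated; the closest known reaction type is the HBr-catalysed rearrangement of 2,2-dibromo ketones to 2,4-dibromo ketones by debromination and rebromination.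

Step 5
Reactants: 9 3,4-dibromo-1-(diphenylmethyl)-1,5-dihydro-2H-pyrrol-2-one
Product: 10 3,4-dibromo-1,5-dihydro-2H-pyrrol-2-one
Conditions: TFA, anisole (5 equiv), 70 °C
Reagents that add atoms: none
Why: SN1 acidolysis of the N-diphenylmethyl lactam with the diphenylmethyl cation trapped by anisole (Friedel–Crafts alkylation) should proceed cleanly because the vinylic bromides and the unsaturated lactam are inert to hot acid and no positive-bromine donor remains to attack the scavenger.

Step 6
Reactants: 10 3,4-dibromo-1,5-dihydro-2H-pyrrol-2-one
Product: 11 2,3,4-tribromo-1H-pyrrole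
Conditions: POBr3 (1.5 equiv), ClCH2CH2Cl, 60 °C; cold aq. NaHCO3 quench; use crude
Reagents that add atoms: phosphorus oxybromide, O=P(Br)(Br)Br
Why: Deoxybromination of a 3-pyrrolin-2-one to a 2-bromopyrrole is expected, since the lactam oxygen is phosphorylated, bromide displaces the phosphate at C2 (Vilsmeier-type activation) and a proton shift from C5 to nitrogen gives the aromatic ring.

Step 7
Reactants: 11 2,3,4-tribromo-1H-pyrrole
Product: 12 2,3,4,5-tetrabromo-1H-pyrrole (tetrabromopyrrole)
Conditions: NBS (1.05 equiv), THF, –78 to 0 °C, dark
Reagents that add atoms: N-bromosuccinimide, O=C1CCC(=O)N1Br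
Why: Electrophilic aromatic bromination with NBS should occur at C5, the only free position and an alpha-position of the pyrrole, under the cold conditions that serve for exhaustive bromination of pyrrole itself.

**Compound list**

1 | tribromoacetic acid | OC(=O)C(Br)(Br)Br | starting material
2 | tribromoacetyl chloride | ClC(=O)C(Br)(Br)Br | intermediate
3 | diphenylmethanamine (benzhydrylamine) | NC(c1ccccc1)c1ccccc1 | starting material
4 | acetaldehyde | CC=O | starting material
5 | (E)-N-(diphenylmethyl)ethan-1-imine | C/C=N/C(c1ccccc1)c1ccccc1 | intermediate (not isolated)
6 | 2,2,2-tribromo-N-(diphenylmethyl)-N-vinylacetamide | C=CN(C(c1ccccc1)c1ccccc1)C(=O)C(Br)(Br)Br | intermediate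
7 | 3,3-dibromo-1-(diphenylmethyl)-1,3-dihydro-2H-pyrrol-2-one | O=C1N(C(c2ccccc2)c2ccccc2)C=CC1(Br)Br | intermediate
8 | 3-bromo-1-(diphenylmethyl)-1H-pyrrol-2-ol | Oc1c(Br)ccn1C(c1ccccc1)c1ccccc1 | intermediate (not isolated)
9 | 3,4-dibromo-1-(diphenylmethyl)-1,5-dihydro-2H-pyrrol-2-one | O=C1C(Br)=C(Br)CN1C(c1ccccc1)c1ccccc1 | intermediate
10 | 3,4-dibromo-1,5-dihydro-2H-pyrrol-2-one | O=C1NCC(Br)=C1Br | intermediate
11 | 2,3,4-tribromo-1H-pyrrole | Brc1[nH]cc(Br)c1Br | intermediate
12 | 2,3,4,5-tetrabromo-1H-pyrrole | Brc1[nH]c(Br)c(Br)c1Br | target

**Count**

Total steps: 7. Longest linear sequence: 7 steps (1 to 12).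

**Steps most likely to fail**

1. Step 4 (bromine migration). The redistribution of positive bromine may stop at other positional isomers, or disproportionate into mono- and tribrominated lactams, instead of draining to the C4 position. The fallback sets out from 7 and comes back at 9, using two known operations. Enamide beta-bromination with NBS (1.0 equiv, CH2Cl2, 0 °C, dark) should give 3,3,4-tribromo-1-(diphenylmethyl)-1,3-dihydro-2H-pyrrol-2-one F1. Aqueous Na2SO3 then removes one positive bromine from C3, as sulfite does with alpha,alpha-dibromo carbonyl compounds, and protonation of the resulting enolate at C5 should give 9.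

2. Step 3 (key step). Reversible 4-exo closure may lead to reduction or oligomerisation, and the copper complex may abstract a second bromine from the doubly activated C3 of the product so that it is consumed as it forms. The fallback sets out from 3 and comes back at 9, closing the ring at the N1–C2 amide bond instead. Amine 3 is combined with mucobromic acid ((Z)-2,3-dibromo-4-oxobut-2-enoic acid, commercial) and NaBH(OAc)3 in CH2Cl2–AcOH. Reductive amination should give (Z)-2,3-dibromo-4-[(diphenylmethyl)amino]but-2-enoic acid F2, which lactamises in the flask to 9.

3. Step 6 (POBr3). Activation of the electron-poor lactam may be sluggish, and the N-unsubstituted bromopyrrole may decompose or scramble its bromines under hot acidic phosphorus reagents. The fallback sets out from 10 and comes back at 12, introducing the C2 bromine by electrophilic bromination instead of deoxybromination.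
   - Boc2O and DMAP in MeCN should give tert-butyl 3,4-dibromo-2-oxo-2,5-dihydro-1H-pyrrole-1-carboxylate F3.
   - i-Bu2AlH in CH2Cl2 at –78 °C should reduce the activated carbonyl to racemic tert-butyl 3,4-dibromo-2-hydroxy-2,5-dihydro-1H-pyrrole-1-carboxylate F4, which dehydrates on mild acidic work-up to tert-butyl 3,4-dibromo-1H-pyrrole-1-carboxylate F5.
   - NaOMe in MeOH should remove the carbamate to give 3,4-dibromo-1H-pyrrole F6.
   - NBS (2.1 equiv) in THF at –78 °C should brominate C2 and C5 to give 12.

**Further compounds**

F1 | step 4 | 3,3,4-tribromo-1-(diphenylmethyl)-1,3-dihydro-2H-pyrrol-2-one | O=C1N(C(c2ccccc2)c2ccccc2)C=C(Br)C1(Br)Br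
F2 | step 3 | (Z)-2,3-dibromo-4-[(diphenylmethyl)amino]but-2-enoic acid | OC(=O)/C(Br)=C(Br)\CNC(c1ccccc1)c1ccccc1
F3 | step 6 | tert-butyl 3,4-dibromo-2-oxo-2,5-dihydro-1H-pyrrole-1-carboxylate | O=C1C(Br)=C(Br)CN1C(=O)OC(C)(C)C
F4 | step 6 | tert-butyl 3,4-dibromo-2-hydroxy-2,5-dihydro-1H-pyrrole-1-carboxylate (racemic) | OC1C(Br)=C(Br)CN1C(=O)OC(C)(C)C
F5 | step 6 | tert-butyl 3,4-dibromo-1H-pyrrole-1-carboxylate | CC(C)(C)OC(=O)n1cc(Br)c(Br)c1
F6 | step 6 | 3,4-dibromo-1H-pyrrole | Brc1c[nH]cc1Br
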